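(All constants are those of an exercise, and the outcome is calculated.)

Watch the temperature first: from 60 °C to 30 °C the constant k into the dormant form falls from 0.265 h⁻¹ to 0.00922 h⁻¹, and the release constant k/K falls from 0.126 h⁻¹ to 0.00367 h⁻¹.

all flasks: starting material 0.042 M; protic impurity 0.0126 M; time 3.0 d
- autumn: at 30 °C until 40 h, from then on at 60 °C
- winter: temperature 60 °C
- noon: temperature 30 °C

    starting material ⇌ dormant form (K1 = 2.1, k1 = 0.265 h⁻¹, Ea1 = 94.0 kJ mol⁻¹, ΔH1 = −5.00 kJ mol⁻¹)
    starting material + protic impurity → quenched substrate (k2 = 50.8 L mol⁻¹ h⁻¹, Ea2 = 68.0 kJ mol⁻¹)
    starting material + starting material ⇌ product (K3 = 52 L mol⁻¹, k3 = 90.9 L mol⁻¹ h⁻¹, Ea3 = 49.0 kJ mol⁻¹, ΔH3 = −9.00 kJ mol⁻¹)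
    (constants at 60 °C)

- percentages count the starting material that a species holds: one product counts as two
- where a step has two of a species, its rate is k times that concentration squared, and two are used at each turn
- all constants are for 60 °C and move with temperature by the activation energies and enthalpies

- the flask with the highest amount of product, in percent of the starting material charged ("all alike" if they lie within 1.5 percentage points) (autumn / winter / noon / all alike)
- final product, as a percentage of the starting material charged, in autumn
- final product, as a percentage of the starting material charged, in winter
- final product, as a percentage of the starting material charged, in noon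

Count in fractions of the charge: a for free starting material, p for product, y for dormant form. Assume that the protic impurity ends wholly as quenched substrate. That leaves a pool w = 0.700.

Scale the constants with the factor 11 of the impurity step. At 30 °C the equilibrium constant of the product step becomes 71.7 L mol⁻¹ and the dormant constant K becomes 2.51.

Write p = b times a squared, where b is twice that constant times the charge: 4.37 at 60 °C, 6.02 at 30 °C.

Carry one number, the release count θ = kt/K, the run time over the lifetime of the dormant form. In noon it is 0.264.

Winter has θ = 9.09. Autumn has 4.04 after its change at 40 h. Both exceed 1, so take equilibrium, thermodynamic control, with y = Ka: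

Winter and autumn: a = 0.180, p = 0.142

Noon has a count below 1, so the dormant form lags: kinetic control. Bracket noon at 3.0 d:

Above, with y = 0: a = 0.268, p = 0.432

Below, at equilibrium: a = 0.157, p = 0.149

Now treat y as the correction, y = Ka(1 − exp(−θ)):

With the upper a: y = 0.156, then a = 0.229, p = 0.315

With that lower a: y = 0.133, then a = 0.235, p = 0.332

The forecast gives 14.1 % for autumn, 14.1 % for winter and 32 % for noon, with the most in noon, says “noon stays kinetically trapped”, and its noon figure lies inside my tightened bracket.

The flasks give 14.2 % in autumn, 14.2 % in winter and 32.5 % in noon, the most in noon, and noon falls between 0.315 and 0.332. Left ten times as long, noon reads 15.1 % at 30.0 d, beside the lower bound 0.149. Its count there is 2.64, and exp(−θ) is 0.0714.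

Take autumn read at 20 h, before its change, still at 30 °C. The count is 0.0735, and with a = 0.268 it gives y = 0.0477. The computed reading is 5.52 % dormant form beside 46.7 % product.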